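The route rests on disconnecting the C2–C3 bond of the 2,3-dihydrobenzofuran (benzofuran numbering; ring A is its benzo ring). In the open form, C2 is an OCH2 carbon whose hydridic C–H bonds are activated by O1 and by the 3,4-dioxygenated aryl ring. These bonds lie 1,5 to C3, which is flanked by ring A and the 3,5-dioxygenated ring. A rhodium donor/donor carbene at C3, generated from a benzophenone hydrazone that already carries the stilbene, inserts enantioselectively into one of them, closing the furan ring and fixing C3 in one operation. Global demethylation with thermodynamic C2 epimerization then gives the trans target.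

Key step: step 5

Assumption (remark on the chemistry): Rh2(S-PTAD)4, dirhodium tetrakis[(S)-(1-adamantyl)(phthalimido)acetate], is taken to deliver the (3S) configuration at the carbene-derived carbon; if the sense of induction proves opposite, the enantiomeric catalyst Rh2(R-PTAD)4 is used with no other change.

Step 1
Reactants: 1 1-bromo-2,4-dimethoxybenzene; 2 3,5-dimethoxybenzoyl chloride
Product: 4 (5-bromo-2-hydroxy-4-methoxyphenyl)(3,5-dimethoxyphenyl)methanone, via ortho-methoxy ketone 3 (not isolated)
Conditions: AlCl3 (3 equiv), CH2Cl2, 0 °C → reflux; aq. HCl work-up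
Reagents that add atoms: none
Why: Friedel–Crafts acylation should occur at C5 of 1, the unhindered position para to one methoxy group and ortho to the other, and the excess AlCl3 should then cleave only the methyl ether ortho to the new carbonyl through its six-membered aluminium chelate (chelation-directed demethylation), leaving the phenol needed for the next step.

Step 2
Reactants: 4 (5-bromo-2-hydroxy-4-methoxyphenyl)(3,5-dimethoxyphenyl)methanone; 5 3,4-dimethoxybenzyl bromide
Product: 6 {5-bromo-2-[(3,4-dimethoxybenzyl)oxy]-4-methoxyphenyl}(3,5-dimethoxyphenyl)methanone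
Conditions: K2CO3, DMF, 60 °C
Reagents that add atoms: none
Why: Williamson etherification, in which carbonate in DMF deprotonates the carbonyl-chelated phenol and the phenoxide displaces bromide from the activated benzylic halide by an SN2 reaction, installing the OCH2Ar unit whose carbon becomes C2.

Step 3
Reactants: 6 {5-bromo-2-[(3,4-dimethoxybenzyl)oxy]-4-methoxyphenyl}(3,5-dimethoxyphenyl)methanone; 7 3,5-dimethoxystyrene
Product: 8 {2-[(3,4-dimethoxybenzyl)oxy]-5-[(E)-2-(3,5-dimethoxyphenyl)ethenyl]-4-methoxyphenyl}(3,5-dimethoxyphenyl)methanone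
Conditions: Pd(OAc)2 (5 mol %), P(o-tol)3 (10 mol %), Et3N, DMF, 110 °C
Reagents that add atoms: none
Why: Mizoroki–Heck reaction, in which oxidative addition of the aryl bromide to zerovalent palladium, syn carbopalladation of the styrene at its terminal carbon and syn β-hydride elimination should give the E-stilbene while the ketone and the benzyl ether stay untouched.

Step 4
Reactants: 8 {2-[(3,4-dimethoxybenzyl)oxy]-5-[(E)-2-(3,5-dimethoxyphenyl)ethenyl]-4-methoxyphenyl}(3,5-dimethoxyphenyl)methanone
Product: 9 hydrazone of ketone 8 (C=N–NH2, mixture of C=N isomers)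
Conditions: N2H4·H2O (10 equiv), AcOH (cat.), EtOH, 90 °C (sealed tube), argon
Reagents that add atoms: hydrazine (used as the hydrate), NN
Why: Acid-catalysed condensation of the diaryl ketone with excess hydrazine should give the N-unsubstituted hydrazone (the excess suppresses azine formation, argon prevents diimide generation and thus reduction of the stilbene), and its C=N geometry is irrelevant because it is lost in the diazo compound.

Step 5
Reactants: 9 hydrazone of ketone 8
Product: 11 (2R,3S)-2-(3,4-dimethoxyphenyl)-3-(3,5-dimethoxyphenyl)-5-[(E)-2-(3,5-dimethoxyphenyl)ethenyl]-6-methoxy-2,3-dihydro-1-benzofuran (2,3-cis), via diazo compound 10 (not isolated)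
Conditions: MnO2 (8 equiv), CH2Cl2, 0 °C; filtration through Celite; then slow addition to Rh2(S-PTAD)4 (1 mol %), CH2Cl2/MeCN, 0 °C
Reagents that add atoms: none
Why: MnO2 dehydrogenates the hydrazone to the diaryldiazomethane 10, which loses N2 on the divalent-rhodium paddlewheel carboxylate to give a donor/donor rhodium carbene at the future C3; the carbene inserts into one of the two enantiotopic C–H bonds of the OCH2 group (future C2) through a concerted, asynchronous three-centre transition state with hydride-shift character. The closest known reaction type is the enantioselective intramolecular 1,5-C–H insertion of donor/donor carbenes, made from 2-(benzyloxy)benzophenone hydrazones, into benzylic ether C–H bonds to give 2,3-diaryl-2,3-dihydrobenzofurans. The furan ring (O1–C2–C3–C3a–C7a) closes by formation of the C2–C3 bond in a 1,5-insertion mode through a five-membered transition state. The configuration at C3 is controlled by the chiral carboxylate ligands of the catalyst, which differentiate the two faces of the carbene, and the cis relation at C2 should follow from the concerted insertion geometry in which the 3,4-dimethoxyphenyl group points away from the ligand wall. The step needs chemoselectivity for the intramolecular insertion over azine formation and over attack on the stilbene; this should be secured by the doubly activated C–H bond (α-oxygen, electron-rich aryl) held five atoms from the carbene carbon, by the low electrophilicity of a donor/donor carbene towards a 1,2-disubstituted alkene and by slow addition at low concentration. Only the C3 configuration has to persist, because C2 is equilibrated in step 6.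

Step 6
Reactants: 11 (2R,3S)-cis heptamethyl ether
Product: 13 5-[(2S,3S)-2-(3,4-dihydroxyphenyl)-5-[(E)-2-(3,5-dihydroxyphenyl)ethenyl]-6-hydroxy-2,3-dihydro-1-benzofuran-3-yl]benzene-1,3-diol (2,3-trans), via quinone methide 12 (not isolated)
Conditions: BBr3 (14 equiv), CH2Cl2, −78 °C → rt; ice-water quench
Reagents that add atoms: none
Why: BBr3 should cleave the seven aryl methyl ethers (Lewis acid–base adduct, then SN2 attack of bromide at methyl) and, being a benzylic-ether-cleaving Lewis acid, also ionize the C2–O1 bond with help from the para oxygen of the 3,4-dioxygenated ring, so that the ring-opened quinone methide 12 recloses by 5-exo-trig oxa-Michael addition of the ring A phenol under thermodynamic control to the trans (2S,3S) isomer, while C3, which is not ionizable, keeps the configuration set in step 5.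

Compound list
1 | 1-bromo-2,4-dimethoxybenzene | COc1ccc(Br)c(OC)c1 | starting material
2 | 3,5-dimethoxybenzoyl chloride | COc1cc(OC)cc(C(=O)Cl)c1 | starting material
3 | (5-bromo-2,4-dimethoxyphenyl)(3,5-dimethoxyphenyl)methanone | COc1cc(OC)cc(C(=O)c2cc(Br)c(OC)cc2OC)c1 | intermediate (not isolated)
4 | (5-bromo-2-hydroxy-4-methoxyphenyl)(3,5-dimethoxyphenyl)methanone | COc1cc(OC)cc(C(=O)c2cc(Br)c(OC)cc2O)c1 | intermediate
5 | 3,4-dimethoxybenzyl bromide | COc1ccc(CBr)cc1OC | starting material
6 | {5-bromo-2-[(3,4-dimethoxybenzyl)oxy]-4-methoxyphenyl}(3,5-dimethoxyphenyl)methanone | COc1cc(OC)cc(C(=O)c2cc(Br)c(OC)cc2OCc2ccc(OC)c(OC)c2)c1 | intermediate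
7 | 3,5-dimethoxystyrene | C=Cc1cc(OC)cc(OC)c1 | starting material
8 | {2-[(3,4-dimethoxybenzyl)oxy]-5-[(E)-2-(3,5-dimethoxyphenyl)ethenyl]-4-methoxyphenyl}(3,5-dimethoxyphenyl)methanone | COc1cc(OC)cc(C(=O)c2cc(/C=C/c3cc(OC)cc(OC)c3)c(OC)cc2OCc2ccc(OC)c(OC)c2)c1 | intermediate
9 | hydrazone of ketone 8 (C=N–NH2, mixture of C=N isomers) | COc1cc(OC)cc(C(=NN)c2cc(/C=C/c3cc(OC)cc(OC)c3)c(OC)cc2OCc2ccc(OC)c(OC)c2)c1 | intermediate
10 | diaryldiazomethane derived from 9 | COc1cc(OC)cc(C(=[N+]=[N-])c2cc(/C=C/c3cc(OC)cc(OC)c3)c(OC)cc2OCc2ccc(OC)c(OC)c2)c1 | intermediate (not isolated)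
11 | (2R,3S)-2-(3,4-dimethoxyphenyl)-3-(3,5-dimethoxyphenyl)-5-[(E)-2-(3,5-dimethoxyphenyl)ethenyl]-6-methoxy-2,3-dihydro-1-benzofuran (2,3-cis) | COc1cc(OC)cc(/C=C/c2cc3c(cc2OC)O[C@@H](c2ccc(OC)c(OC)c2)[C@H]3c2cc(OC)cc(OC)c2)c1 | intermediate
12 | ring-opened para-quinone methide (drawn as the free phenol, C3 configuration as in 11; present in the flask as its boron aryloxide or protonated form) | O=C1C=CC(=C[C@@H](c2cc(O)cc(O)c2)c2cc(/C=C/c3cc(O)cc(O)c3)c(O)cc2O)C=C1O | intermediate (not isolated)
13 | 5-[(2S,3S)-2-(3,4-dihydroxyphenyl)-5-[(E)-2-(3,5-dihydroxyphenyl)ethenyl]-6-hydroxy-2,3-dihydro-1-benzofuran-3-yl]benzene-1,3-diol (2,3-trans) | Oc1cc(O)cc(/C=C/c2cc3c(cc2O)O[C@H](c2ccc(O)c(O)c2)[C@H]3c2cc(O)cc(O)c2)c1 | target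

Total step count: 6
Longest linear sequence: 6 steps (1 → 4 → 6 → 8 → 9 → 11 → 13)

Steps most likely to fail

Step 5 (key step). The carbene may be diverted before it reaches the benzylic C–H bond, either by azine formation with unreacted diazo compound or by capture by the stilbene of a second molecule. The facial selectivity at the carbene carbon may also be eroded by the large styryl substituent on ring A. The fallback closes the ring before the stilbene exists. It sets out from 6: condensation with hydrazine (N2H4·H2O, AcOH cat., EtOH, 90 °C) should give the bromo hydrazone F1, MnO2 in CH2Cl2 should give the bromo diazo compound F2 (not isolated), and Rh2(S-PTAD)4 should close the ring to the bromo cis-dihydrobenzofuran F3. A Mizoroki–Heck coupling of F3 with 7 (Pd(OAc)2, P(o-tol)3, Et3N, DMF, 110 °C) then comes back to the route at 11.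

Step 6. The ring-opened benzylic cation may fail to reclose cleanly while seven demethylations are still in progress. It could lose the C3 proton to a triarylethene, which would erase C3, or add to the stilbene of another molecule. Equilibration may also stop at a mixture of cis and trans heptaphenols that is hard to separate. The fallback takes the stereochemical correction out of the deprotection. It sets out from 11: catalytic trifluoroacetic acid in CH2Cl2 at rt should equilibrate C2 through the para-methoxy-stabilised benzylic cation to the trans heptamethyl ether F4, which is neutral and can be purified by chromatography and checked for C3 integrity. Demethylation of F4 with the milder couple BCl3/n-Bu4NI (CH2Cl2, −78 → 0 °C), which now has no stereochemical task, comes back to the route at 13.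

Step 1. The acylation may take a wrong course under AlCl3: attack at the position between the two methoxy groups, migration or loss of bromine, self-acylation of the electron-rich acid chloride, or cleavage of more than one methyl ether. The fallback builds the ketone by carbonyl addition instead of electrophilic aromatic substitution. It sets out from 5 and the commercial 5-bromo-2-hydroxy-4-methoxybenzaldehyde F5: etherification (K2CO3, DMF, 60 °C) should give the aldehyde ether F6, and addition of the commercial 3,5-dimethoxyphenylmagnesium chloride F7 (THF, 0 °C; water quench) should give the diaryl carbinol F8. Oxidation of this doubly benzylic alcohol with MnO2 (CH2Cl2, rt) comes back to the route at 6, bypassing 4.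

Further compounds
F1 | step 5 | hydrazone of bromo ketone 6 (C=N–NH2, mixture of C=N isomers) | COc1cc(OC)cc(C(=NN)c2cc(Br)c(OC)cc2OCc2ccc(OC)c(OC)c2)c1
F2 | step 5 | diaryldiazomethane derived from F1 | COc1cc(OC)cc(C(=[N+]=[N-])c2cc(Br)c(OC)cc2OCc2ccc(OC)c(OC)c2)c1
F3 | step 5 | (2R,3S)-5-bromo-2-(3,4-dimethoxyphenyl)-3-(3,5-dimethoxyphenyl)-6-methoxy-2,3-dihydro-1-benzofuran (2,3-cis) | Brc1cc2c(cc1OC)O[C@@H](c1ccc(OC)c(OC)c1)[C@H]2c1cc(OC)cc(OC)c1
F4 | step 6 | (2S,3S)-2-(3,4-dimethoxyphenyl)-3-(3,5-dimethoxyphenyl)-5-[(E)-2-(3,5-dimethoxyphenyl)ethenyl]-6-methoxy-2,3-dihydro-1-benzofuran (2,3-trans) | COc1cc(OC)cc(/C=C/c2cc3c(cc2OC)O[C@H](c2ccc(OC)c(OC)c2)[C@H]3c2cc(OC)cc(OC)c2)c1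
F5 | step 1 | 5-bromo-2-hydroxy-4-methoxybenzaldehyde | COc1cc(O)c(C=O)cc1Br
F6 | step 1 | 5-bromo-2-[(3,4-dimethoxybenzyl)oxy]-4-methoxybenzaldehyde | COc1cc(OCc2ccc(OC)c(OC)c2)c(C=O)cc1Br
F7 | step 1 | 3,5-dimethoxyphenylmagnesium chloride | COc1cc(OC)cc([Mg]Cl)c1
F8 | step 1 | {5-bromo-2-[(3,4-dimethoxybenzyl)oxy]-4-methoxyphenyl}(3,5-dimethoxyphenyl)methanol (racemic) | COc1cc(OC)cc(C(O)c2cc(Br)c(OC)cc2OCc2ccc(OC)c(OC)c2)c1
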